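**Remark:** read from the SMILES, the target is (2S) at the chromene carbon, (1S) at the cyclohexene carbon and (E) at the chain alkene. Chromene numbering (O1, C2, C3, C4, C4a, C5–C8, C8a) is used for ring positions.

## Retrosynthetic overview

1. Rings: aromatic ring A, 2H-pyran ring B, cyclohexene ring C. The last disconnection is O6–Si of silyl ether 24.
2. Ring B is opened at C4–C4a and O1–C2 together, giving ortho-hydroxyarylboronate 22 and (R)-tertiary propargylic carbonate 18. The enabling feature is that the O1–C2(sp3)–C3=C4–C4a segment of ring B is a cycloisomerised ortho-allenylphenol: C3=C4 is the surviving allene π bond, C2 is the allene terminus that takes O1, and C4a and C8a(O1) are neighbours on ring A. C2 is therefore set by a centre → axis → centre relay, not by telling methyl from chain.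
3. 18 ← alkynol 17 ← epoxy chloride 15 ← Sharpless epoxide 14 of (E)-allylic alcohol 13; the quaternary C–O carbon of 14 becomes C2.
4. 13 ← alkylation of (S)-sulfone 7 with 8-bromogeranyl acetate 10 (both (E)-alkenes come from geranyl acetate); 7 ← decarboxylative Claisen [3,3] shift of ester 4 ← CBS alcohol 2.
5. Ring order: ring C is bought (enone 1) and its stereocentre set by the [3,3] shift; ring A is bought (phenol 19); ring B is formed last, in step 14.

Key step: step 14

## Route

Step 1
Reactants: 1 2,4,4-trimethylcyclohex-2-en-1-one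
Product: 2 (1R)-2,4,4-trimethylcyclohex-2-en-1-ol
Conditions: (S)-2-methyl-CBS-oxazaborolidine [(3aS)-1-methyl-3,3-diphenyltetrahydro-1H,3H-pyrrolo[1,2-c][1,3,2]oxazaborole] (10 mol %), BH3·SMe2, THF, −20 °C; MeOH quench
Reagents that add atoms: none
Why: Corey–Bakshi–Shibata reduction, in which the oxazaborolidine–borane complex treats the 2-methylalkene arm as the large group and should deliver hydride to the face that gives the (R) carbinol.

Step 2
Reactants: 2 (1R)-2,4,4-trimethylcyclohex-2-en-1-ol; 3 (4-methylphenylsulfonyl)acetic acid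
Product: 4 (1R)-2,4,4-trimethylcyclohex-2-en-1-yl (4-methylphenylsulfonyl)acetate
Conditions: DCC, DMAP (cat.), CH2Cl2, 0 → 25 °C
Reagents that add atoms: none
Why: Steglich esterification of a secondary allylic alcohol, which leaves the carbinol centre untouched.

Step 3
Reactants: 4 (1R)-2,4,4-trimethylcyclohex-2-en-1-yl (4-methylphenylsulfonyl)acetate
Product: 7 1-methyl-4-({[(1S)-2,6,6-trimethylcyclohex-2-en-1-yl]methyl}sulfonyl)benzene, via silyl ketene acetal 5 (not isolated), via rearranged silyl ester 6 (not isolated)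
Conditions: N,O-bis(trimethylsilyl)acetamide (0.3 equiv), KOAc (0.1 equiv), toluene, 110 °C
Reagents that add atoms: none
Why: Decarboxylative Claisen rearrangement (Ireland–Claisen [3,3] shift of the silyl ketene acetal, then acetate-triggered loss of CO2 from the α-sulfonyl silyl ester); the suprafacial shift should carry the (R) C–O centre across the allyl unit to the new C–C bond beside the gem-dimethyl carbon and set the ring stereocentre as (S).

Step 4
Reactants: 8 geranyl acetate
Product: 9 (2E,6E)-8-hydroxy-3,7-dimethylocta-2,6-dien-1-yl acetate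
Conditions: SeO2 (10 mol %), t-BuOOH (3 equiv), salicylic acid (10 mol %), CH2Cl2, 25 °C
Reagents that add atoms: tert-butyl hydroperoxide, CC(C)(C)OO
Why: Sharpless–Umbreit allylic oxidation (ene reaction then [2,3] shift of the allylseleninic acid), which is selective for the (E)-methyl group of the electron-richer distal alkene and keeps both alkene geometries.

Step 5
Reactants: 9 (2E,6E)-8-hydroxy-3,7-dimethylocta-2,6-dien-1-yl acetate
Product: 10 (2E,6E)-8-bromo-3,7-dimethylocta-2,6-dien-1-yl acetate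
Conditions: CBr4, PPh3, CH2Cl2, 0 °C
Reagents that add atoms: carbon tetrabromide, BrC(Br)(Br)Br
Why: Appel bromination of a primary allylic alcohol under neutral conditions, which should proceed without allylic transposition at 0 °C.

Step 6
Reactants: 7 1-methyl-4-({[(1S)-2,6,6-trimethylcyclohex-2-en-1-yl]methyl}sulfonyl)benzene; 10 (2E,6E)-8-bromo-3,7-dimethylocta-2,6-dien-1-yl acetate
Product: 11 (2E,6E)-3,7-dimethyl-9-(4-methylphenylsulfonyl)-9-[(1S)-2,6,6-trimethylcyclohex-2-en-1-yl]nona-2,6-dien-1-yl acetate (mixture at C9)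
Conditions: n-BuLi (1.05 equiv), THF, −78 °C; then 10, −78 → −40 °C
Reagents that add atoms: none
Why: SN2 alkylation of an α-lithio sulfone with a primary allylic bromide, a standard terpenoid chain coupling in which an allylic acetate is tolerated at low temperature; the new sulfonyl-bearing centre is removed in step 7.

Step 7
Reactants: 11 (2E,6E)-3,7-dimethyl-9-(4-methylphenylsulfonyl)-9-[(1S)-2,6,6-trimethylcyclohex-2-en-1-yl]nona-2,6-dien-1-yl acetate
Product: 13 (2E,6E)-3,7-dimethyl-9-[(1S)-2,6,6-trimethylcyclohex-2-en-1-yl]nona-2,6-dien-1-ol, via desulfonylated acetate 12 (not isolated)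
Conditions: Na(Hg) (6 % Na), MeOH/THF, −20 → 25 °C
Reagents that add atoms: none
Why: Reductive desulfonylation by electron transfer from sodium amalgam, after which the methoxide formed transesterifies the acetate; the sulfone is not allylic, so no alkene transposition is expected.

Step 8
Reactants: 13 (2E,6E)-3,7-dimethyl-9-[(1S)-2,6,6-trimethylcyclohex-2-en-1-yl]nona-2,6-dien-1-ol
Product: 14 {(2R,3R)-3-methyl-3-[(3E)-4-methyl-6-[(1S)-2,6,6-trimethylcyclohex-2-en-1-yl]hex-3-en-1-yl]oxiran-2-yl}methanol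
Conditions: Ti(OiPr)4 (10 mol %), D-(−)-diethyl tartrate (12 mol %), t-BuOOH (2 equiv), 4 Å MS, CH2Cl2, −20 °C
Reagents that add atoms: tert-butyl hydroperoxide, CC(C)(C)OO
Why: Sharpless asymmetric epoxidation, which touches only the allylic-alcohol alkene and with D-(−)-diethyl tartrate should give the (2R,3R)-epoxide of this (E)-3,3-disubstituted allylic alcohol, fixing the quaternary C–O carbon.

Step 9
Reactants: 14 {(2R,3R)-3-methyl-3-[(3E)-4-methyl-6-[(1S)-2,6,6-trimethylcyclohex-2-en-1-yl]hex-3-en-1-yl]oxiran-2-yl}methanol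
Product: 15 (2S,3R)-2-(chloromethyl)-3-methyl-3-[(3E)-4-methyl-6-[(1S)-2,6,6-trimethylcyclohex-2-en-1-yl]hex-3-en-1-yl]oxirane
Conditions: PPh3, CCl4, NaHCO3, reflux
Reagents that add atoms: carbon tetrachloride, ClC(Cl)(Cl)Cl
Why: Appel chlorination of the primary alcohol, buffered with bicarbonate so that the acid-sensitive trisubstituted epoxide survives (the descriptor at C2 changes by priority only).

Step 10
Reactants: 15 (2S,3R)-2-(chloromethyl)-3-methyl-3-[(3E)-4-methyl-6-[(1S)-2,6,6-trimethylcyclohex-2-en-1-yl]hex-3-en-1-yl]oxirane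
Product: 17 (3R,6E)-3,7-dimethyl-9-[(1S)-2,6,6-trimethylcyclohex-2-en-1-yl]non-6-en-1-yn-3-ol, via chlorovinyl alkoxide 16 (not isolated)
Conditions: n-BuLi (3.5 equiv), THF, −78 → −30 °C; aq NH4Cl
Reagents that add atoms: none
Why: Base-induced fragmentation of a 2,3-epoxy chloride to a propargylic alcohol (Takano–Yadav protocol): β-elimination opens the epoxide, a second loss of HCl gives the acetylide, and the tertiary C–O centre is not touched and stays (R).

Step 11
Reactants: 17 (3R,6E)-3,7-dimethyl-9-[(1S)-2,6,6-trimethylcyclohex-2-en-1-yl]non-6-en-1-yn-3-ol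
Product: 18 methyl (3R,6E)-3,7-dimethyl-9-[(1S)-2,6,6-trimethylcyclohex-2-en-1-yl]non-6-en-1-yn-3-yl carbonate
Conditions: LiN(SiMe3)2 (1.1 equiv), THF, −78 °C; then ClCO2Me, −78 → 0 °C
Reagents that add atoms: methyl chloroformate, COC(=O)Cl
Why: O-acylation of the lithium tertiary alkoxide with a chloroformate; the amide base removes the hydroxyl proton and not the alkyne C–H.

Step 12
Reactants: 19 4-[(tert-butyldimethylsilyl)oxy]phenol
Product: 20 2-bromo-4-[(tert-butyldimethylsilyl)oxy]phenol
Conditions: NBS (1.0 equiv), CH2Cl2, −20 → 0 °C, dark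
Reagents that add atoms: N-bromosuccinimide, O=C1CCC(=O)N1Br
Why: Electrophilic aromatic bromination ortho to the free hydroxyl, the stronger director, with the para position blocked by the silyloxy group.

Step 13
Reactants: 20 2-bromo-4-[(tert-butyldimethylsilyl)oxy]phenol
Product: 22 4-[(tert-butyldimethylsilyl)oxy]-2-(4,4,5,5-tetramethyl-1,3,2-dioxaborolan-2-yl)phenol, via dilithio phenoxide 21 (not isolated)
Conditions: n-BuLi (2.2 equiv), THF, −78 °C; then i-PrOBpin; aq NH4Cl
Reagents that add atoms: 2-isopropoxy-4,4,5,5-tetramethyl-1,3,2-dioxaborolane, CC(C)OB1OC(C)(C)C(C)(C)O1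
Why: Lithiation–borylation: deprotonation of the phenol, bromine–lithium exchange, and trapping of the aryllithium with a borate ester.

Step 14
Reactants: 18 methyl (3R,6E)-3,7-dimethyl-9-[(1S)-2,6,6-trimethylcyclohex-2-en-1-yl]non-6-en-1-yn-3-yl carbonate; 22 4-[(tert-butyldimethylsilyl)oxy]-2-(4,4,5,5-tetramethyl-1,3,2-dioxaborolan-2-yl)phenol
Product: 24 tert-butyl(dimethyl){[(2S)-2-methyl-2-[(3E)-4-methyl-6-[(1S)-2,6,6-trimethylcyclohex-2-en-1-yl]hex-3-en-1-yl]-2H-chromen-6-yl]oxy}silane, via allenylphenol 23 (not isolated)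
Conditions: Pd2(dba)3 (1 mol %), PPh3 (4 mol %), THF, 25 °C, dark; then, in the same flask, (Ph3P)AuNTf2 (10 mol %), −20 → 0 °C
Reagents that add atoms: none
Why: Proposed new method: zerovalent palladium should ionise carbonate 18 in an anti SN2′ oxidative addition (loss of CO2, methoxide on palladium), transmetalate with boronate 22 and reductively eliminate at the alkyne terminus, which forms C4–C4a and turns the (R) C–O centre into the (aS) axis of allenylphenol 23; the closest known reaction type is the anti-stereospecific palladium-catalysed coupling of enantioenriched tertiary propargylic esters and carbonates with arylzinc and arylboron reagents. Cationic monovalent gold should then bind the distal C2=C3 π bond of 23 anti to the tethered hydroxyl, and the phenol oxygen should add to C2 in a 6-endo-trig closure of ring B, followed by protodeauration at C3; the closest known reaction type is the gold-catalysed cycloisomerisation of β-hydroxyallenes to dihydropyrans with axis-to-centre transfer. The new stereocentre C2 is controlled by the allene axis: the aryl group lies anti to the departed carbonate and O1 can reach C2 only from the aryl side, so O1 replaces the carbonate oxygen with net inversion and (R)-18 should give (2S)-24 without any reagent having to tell methyl from the chain. The step needs anti over syn SN2′ arylation at the alkyne terminus (favoured by the terminal alkyne and the PPh3-ligated η1-allenyl complex), 6-endo over 5-exo closure (favoured by the disubstituted allene terminus, which best carries positive charge), and a metal-mediated closure that outruns the racemising thermal [1,5]-hydrogen shift/oxa-6π path through the planar ortho-quinone methide (favoured by low temperature and a fast gold catalyst added as soon as 18 is consumed).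

Step 15
Reactants: 24 tert-butyl(dimethyl){[(2S)-2-methyl-2-[(3E)-4-methyl-6-[(1S)-2,6,6-trimethylcyclohex-2-en-1-yl]hex-3-en-1-yl]-2H-chromen-6-yl]oxy}silane
Product: 25 (2S)-2-methyl-2-[(3E)-4-methyl-6-[(1S)-2,6,6-trimethylcyclohex-2-en-1-yl]hex-3-en-1-yl]-2H-chromen-6-ol
Conditions: Bu4NF, AcOH (1:1), THF, 0 °C, argon, dark
Reagents that add atoms: none
Why: Fluoride-mediated cleavage of the aryl silyl ether, buffered with acetic acid so that the oxidation-prone chromenol is released as the neutral phenol; no stereocentre is touched.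

## Compound list

1 | 2,4,4-trimethylcyclohex-2-en-1-one | CC1=CC(C)(C)CCC1=O | starting material
2 | (1R)-2,4,4-trimethylcyclohex-2-en-1-ol | O[C@@H]1CCC(C)(C)C=C1C | intermediate
3 | (4-methylphenylsulfonyl)acetic acid | Cc1ccc(cc1)S(=O)(=O)CC(=O)O | starting material
4 | (1R)-2,4,4-trimethylcyclohex-2-en-1-yl (4-methylphenylsulfonyl)acetate | Cc1ccc(cc1)S(=O)(=O)CC(=O)O[C@@H]1CCC(C)(C)C=C1C | intermediate
5 | trimethylsilyl ketene acetal of 4 (alkene geometry open) | Cc1ccc(cc1)S(=O)(=O)C=C(O[Si](C)(C)C)O[C@@H]1CCC(C)(C)C=C1C | intermediate (not isolated)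
6 | trimethylsilyl 2-(4-methylphenylsulfonyl)-2-[(1S)-2,6,6-trimethylcyclohex-2-en-1-yl]acetate (mixture at the α-carbon) | CC1=CCCC(C)(C)[C@@H]1C(C(=O)O[Si](C)(C)C)S(=O)(=O)c1ccc(C)cc1 | intermediate (not isolated)
7 | 1-methyl-4-({[(1S)-2,6,6-trimethylcyclohex-2-en-1-yl]methyl}sulfonyl)benzene | CC1=CCCC(C)(C)[C@@H]1CS(=O)(=O)c1ccc(C)cc1 | intermediate
8 | geranyl acetate | CC(C)=CCC/C(C)=C/COC(C)=O | starting material
9 | (2E,6E)-8-hydroxy-3,7-dimethylocta-2,6-dien-1-yl acetate | OC/C(C)=C/CC/C(C)=C/COC(C)=O | intermediate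
10 | (2E,6E)-8-bromo-3,7-dimethylocta-2,6-dien-1-yl acetate | BrC/C(C)=C/CC/C(C)=C/COC(C)=O | intermediate
11 | (2E,6E)-3,7-dimethyl-9-(4-methylphenylsulfonyl)-9-[(1S)-2,6,6-trimethylcyclohex-2-en-1-yl]nona-2,6-dien-1-yl acetate (mixture at C9) | CC1=CCCC(C)(C)[C@@H]1C(C/C(C)=C/CC/C(C)=C/COC(C)=O)S(=O)(=O)c1ccc(C)cc1 | intermediate
12 | (2E,6E)-3,7-dimethyl-9-[(1S)-2,6,6-trimethylcyclohex-2-en-1-yl]nona-2,6-dien-1-yl acetate | CC1=CCCC(C)(C)[C@@H]1CC/C(C)=C/CC/C(C)=C/COC(C)=O | intermediate (not isolated)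
13 | (2E,6E)-3,7-dimethyl-9-[(1S)-2,6,6-trimethylcyclohex-2-en-1-yl]nona-2,6-dien-1-ol | CC1=CCCC(C)(C)[C@@H]1CC/C(C)=C/CC/C(C)=C/CO | intermediate
14 | {(2R,3R)-3-methyl-3-[(3E)-4-methyl-6-[(1S)-2,6,6-trimethylcyclohex-2-en-1-yl]hex-3-en-1-yl]oxiran-2-yl}methanol | CC1=CCCC(C)(C)[C@@H]1CC/C(C)=C/CC[C@@]2(C)O[C@@H]2CO | intermediate
15 | (2S,3R)-2-(chloromethyl)-3-methyl-3-[(3E)-4-methyl-6-[(1S)-2,6,6-trimethylcyclohex-2-en-1-yl]hex-3-en-1-yl]oxirane | CC1=CCCC(C)(C)[C@@H]1CC/C(C)=C/CC[C@@]2(C)O[C@@H]2CCl | intermediate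
16 | lithium (3R,6E)-1-chloro-3,7-dimethyl-9-[(1S)-2,6,6-trimethylcyclohex-2-en-1-yl]nona-1,6-dien-3-olate (chloroalkene geometry open) | CC1=CCCC(C)(C)[C@@H]1CC/C(C)=C/CC[C@@](C)(O[Li])C=CCl | intermediate (not isolated)
17 | (3R,6E)-3,7-dimethyl-9-[(1S)-2,6,6-trimethylcyclohex-2-en-1-yl]non-6-en-1-yn-3-ol | CC1=CCCC(C)(C)[C@@H]1CC/C(C)=C/CC[C@@](C)(O)C#C | intermediate
18 | methyl (3R,6E)-3,7-dimethyl-9-[(1S)-2,6,6-trimethylcyclohex-2-en-1-yl]non-6-en-1-yn-3-yl carbonate | CC1=CCCC(C)(C)[C@@H]1CC/C(C)=C/CC[C@@](C)(OC(=O)OC)C#C | intermediate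
19 | 4-[(tert-butyldimethylsilyl)oxy]phenol | Oc1ccc(O[Si](C)(C)C(C)(C)C)cc1 | starting material
20 | 2-bromo-4-[(tert-butyldimethylsilyl)oxy]phenol | Oc1ccc(O[Si](C)(C)C(C)(C)C)cc1Br | intermediate
21 | lithium 4-[(tert-butyldimethylsilyl)oxy]-2-lithiophenoxide | [Li]Oc1ccc(O[Si](C)(C)C(C)(C)C)cc1[Li] | intermediate (not isolated)
22 | 4-[(tert-butyldimethylsilyl)oxy]-2-(4,4,5,5-tetramethyl-1,3,2-dioxaborolan-2-yl)phenol | Oc1ccc(O[Si](C)(C)C(C)(C)C)cc1B1OC(C)(C)C(C)(C)O1 | intermediate
23 | 4-[(tert-butyldimethylsilyl)oxy]-2-[(aS,6E)-3,7-dimethyl-9-[(1S)-2,6,6-trimethylcyclohex-2-en-1-yl]nona-1,2,6-trien-1-yl]phenol | CC1=CCCC(C)(C)[C@@H]1CC/C(C)=C/CCC(C)=[C@@]=C([H])c1cc(O[Si](C)(C)C(C)(C)C)ccc1O | intermediate (not isolated)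
24 | tert-butyl(dimethyl){[(2S)-2-methyl-2-[(3E)-4-methyl-6-[(1S)-2,6,6-trimethylcyclohex-2-en-1-yl]hex-3-en-1-yl]-2H-chromen-6-yl]oxy}silane | CC1=CCCC(C)(C)[C@@H]1CC/C(C)=C/CC[C@@]1(C)C=Cc2cc(O[Si](C)(C)C(C)(C)C)ccc2O1 | intermediate
25 | (2S)-2-methyl-2-[(3E)-4-methyl-6-[(1S)-2,6,6-trimethylcyclohex-2-en-1-yl]hex-3-en-1-yl]-2H-chromen-6-ol | CC1=CCCC(C)(C)[C@@H]1CC/C(C)=C/CC[C@@]1(C)C=Cc2cc(O)ccc2O1 | target

## Step count and risks

Total step count: 15. Longest linear sequence: 11 steps (1, 2, 3, 6, 7, 8, 9, 10, 11, 14, 15).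

**Step 14 (key step).** What may go wrong: the free allenylphenol may close without metal through the [1,5]-hydrogen shift/oxa-6π path, or the aryl allene may be racemised by gold before the oxygen adds; either would erode the relay to C2. In addition, the phenol may attack the propargyl–palladium intermediate at oxygen, and residual phosphine may inhibit the gold catalyst. The fallback uses known chemistry, sets out from 13 (with 20 as aryl source) and returns at 24. Alcohol 13 is converted with ClCO2Me/pyridine into the allylic methyl carbonate F1. Bromophenol 20 is vinylated (vinylboronic acid pinacol ester, Pd(PPh3)4, K2CO3) to 4-[(tert-butyldimethylsilyl)oxy]-2-vinylphenol F2. Palladium-catalysed asymmetric allylic O-alkylation of F2 with F1 (Pd2(dba)3·CHCl3 and the antipode of the diaminocyclohexane-derived Trost ligand that delivers the (S) ether; the (E)-alkene geometry fixes the sense) gives the branched tertiary aryl ether F3. Ring-closing metathesis of the two vinyl groups with the second-generation Grubbs catalyst then closes ring B at C3=C4 and gives 24.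

**Step 3.** What may go wrong: the [3,3] shift has to form a bond at the alkene carbon flanked by the gem-dimethyl group, and ionisation of the allylic ester with elimination to a diene may outrun it. The fallback sets out from 2 and returns at 7. Alcohol 2 is O-alkylated (KH, Bu3SnCH2I) to the stannylmethyl ether F4. Tin–lithium exchange (n-BuLi, −78 °C) gives the lithiomethyl ether F5, whose suprafacial [2,3]-Wittig–Still rearrangement transfers chirality in the same sense and gives (S)-α-cyclogeraniol F6. Reaction with di-p-tolyl disulfide/PBu3 gives the p-tolyl sulfide F7, and oxidation with H2O2/(NH4)6Mo7O24 gives 7.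

**Step 6.** What may go wrong: C-alkylation of the hindered α-sulfonyl carbanion may be slow, leaving time for attack on the acetate carbonyl or dehydrobromination of 10. The fallback sets out from 4 (with 10) and returns at 11, with the order of the two C–C bond formations reversed. The doubly activated methylene of 4 is alkylated with 10 under mild base (K2CO3, DMF) to give the substituted sulfonylacetate F8. The decarboxylative Claisen rearrangement under the conditions of step 3 then proceeds through the silyl ketene acetal F9 and the rearranged silyl ester F10, and loss of CO2 gives 11.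

Further compounds
F1 | step 14 | methyl (2E,6E)-3,7-dimethyl-9-[(1S)-2,6,6-trimethylcyclohex-2-en-1-yl]nona-2,6-dien-1-yl carbonate | CC1=CCCC(C)(C)[C@@H]1CC/C(C)=C/CC/C(C)=C/COC(=O)OC
F2 | step 14 | 4-[(tert-butyldimethylsilyl)oxy]-2-vinylphenol | Oc1ccc(O[Si](C)(C)C(C)(C)C)cc1C=C
F3 | step 14 | tert-butyl(dimethyl)[4-{[(3S,6E)-3,7-dimethyl-9-[(1S)-2,6,6-trimethylcyclohex-2-en-1-yl]nona-1,6-dien-3-yl]oxy}-3-vinylphenoxy]silane | CC1=CCCC(C)(C)[C@@H]1CC/C(C)=C/CC[C@](C)(Oc1ccc(O[Si](C)(C)C(C)(C)C)cc1C=C)C=C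
F4 | step 3 | tributyl({[(1R)-2,4,4-trimethylcyclohex-2-en-1-yl]oxy}methyl)stannane | CCCC[Sn](CCCC)(CCCC)CO[C@@H]1CCC(C)(C)C=C1C
F5 | step 3 | ({[(1R)-2,4,4-trimethylcyclohex-2-en-1-yl]oxy}methyl)lithium | [Li]CO[C@@H]1CCC(C)(C)C=C1C
F6 | step 3 | [(1S)-2,6,6-trimethylcyclohex-2-en-1-yl]methanol | CC1=CCCC(C)(C)[C@@H]1CO
F7 | step 3 | 1-methyl-4-({[(1S)-2,6,6-trimethylcyclohex-2-en-1-yl]methyl}sulfanyl)benzene | CC1=CCCC(C)(C)[C@@H]1CSc1ccc(C)cc1
F8 | step 6 | (1R)-2,4,4-trimethylcyclohex-2-en-1-yl (4E,8E)-10-acetoxy-4,8-dimethyl-2-(4-methylphenylsulfonyl)deca-4,8-dienoate | Cc1ccc(cc1)S(=O)(=O)C(C/C(C)=C/CC/C(C)=C/COC(C)=O)C(=O)O[C@@H]1CCC(C)(C)C=C1C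
F9 | step 6 | trimethylsilyl ketene acetal of F8 | Cc1ccc(cc1)S(=O)(=O)C(C/C(C)=C/CC/C(C)=C/COC(C)=O)=C(O[Si](C)(C)C)O[C@@H]1CCC(C)(C)C=C1C
F10 | step 6 | trimethylsilyl (4E,8E)-10-acetoxy-4,8-dimethyl-2-(4-methylphenylsulfonyl)-2-[(1S)-2,6,6-trimethylcyclohex-2-en-1-yl]deca-4,8-dienoate | CC1=CCCC(C)(C)[C@@H]1C(C/C(C)=C/CC/C(C)=C/COC(C)=O)(C(=O)O[Si](C)(C)C)S(=O)(=O)c1ccc(C)cc1
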